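The runs were computed on assumed constants; noise was put on by code.

A small charge started the dispute: Tuesday's run held 3 mM of protic impurity, and after 40.0 h its other capture product stood at 2.81 mM, to be set against that charge.

the same everywhere: substrate 0.010 M

|  | first nucleophile | second nucleophile | protic impurity | remark | time |
|---|---|---|---|---|---|
| Tuesday's | 10 mM | 0.024 M | 3 mM | run made earlier |  |
| flask | 10.0 mM | 0.0120 M | 3.00 mM |  | 8.0 d |

- Tuesday's (time / h: other capture product / %, target / %): 3.00: 7.1, 3.4; 5.00: 10.4, 5.3; 8.00: 15.6, 10.5; 10.0: 18.8, 12.9; 15.0: 20.6, 17.0; 25.0: 26.1, 18.1; 40.0: 28.1, 21.3

(readings scatter by 1 percentage point)

* ratio of other capture product to target at 80 min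
* ratio of other capture product to target at 8.0 d
* which of other capture product and target there is more of at 8.0 d

The first chemist reads a stoichiometric cap: the impurity traps a common intermediate mole for mole, and the second nucleophile makes target. On that view the ratio of other capture product to target, 2.09 at 3.00 h on Tuesday, rises when the second nucleophile is cut to 0.0120 M.

The second chemist, and I with her, reads a competition: first and second nucleophile capture one intermediate, so the product ratio follows the nucleophile ratio. That early ratio rests on 3.4 % of target with a scatter of 1 percentage point, so she turns to the later readings. Between 8.00 h and 40.0 h the other capture product grew 1.80-fold and the target 2.03-fold on Tuesday, and she reads the two as growing side by side.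

She reckons other capture product per target, divided by second nucleophile per first nucleophile, the selectivity factor: 0.550 from the last reading, on the charges. This flask has half of Tuesday's second nucleophile, so her ratio is 0.660. Taken on the charges, it serves for both 80 min and 8.0 d, with target ahead.

The forecast takes the first chemist's side, with 4.2 at 80 min on the ground that “Halving that concentration doubles it”, and with 0.85 at 8.0 d and target ahead.

The flask gives 0.710 at 80 min and 0.635 at 8.0 d, with 25.1 % of target against 16.0 % of other capture product.

    substrate → intermediate (k = 0.0900 /h)
    first nucleophile + intermediate → target (k = 180 /M/h)
    second nucleophile + intermediate → other capture product (k = 110 /M/h)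
    intermediate → solvolysis product (k = 3.60 /h)
    first nucleophile → decomposition product (k = 2.60 × 10⁻⁵ /h)
    intermediate → decomposed reagent (k = 0.0620 /h)
    second nucleophile + protic impurity → quenched reagent (k = 19.0 /M/h)

The first chemist's mole-for-mole count holds for the impurity itself: at 8.00 d this flask holds 0.00300 M of quenched reagent with 0 % of protic impurity left, though the impurity takes that from the second nucleophile and not from the intermediate. The neighbouring flask charges 0.040 M of first nucleophile, and the same factor gives 0.165 for it. That neighbour gives 0.177 at 80 min and 0.155 at 8.0 d. It ends with 58.6 % of target beside 31.7 % of solvolysis product.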